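## Retrosynthetic overview

1. The last bond is C4′=C5′, made by diene cross-metathesis of east alkene 8 with west diene 18.
2. The 5E-alkylidene comes from anti-elimination of water from the 5,1′-anti aldol 6. Aldol 6 is made by a dearomatising vinylogous aldol addition of silyloxyfuran 4 to aldehyde 2.
3. C2′, the only stereocentre, is set by enantioselective branched mono-hydroformylation of the twofold-symmetric penta-1,4-diene 1 (key step).
4. In the west, rings A and B both come from furan-3-ylmethanol 9 and are joined by C5-lithiation/alkylation. The E-trisubstituted alkene is made by hydrozirconation–Negishi vinylation of a 2-alkyne.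
5. No ring is built de novo. Ring C (butenolide) is bought as 3, aromatised to 4 and dearomatised in step 3. Rings A and B are bought as 9 and linked in step 7.

Locants: ring C is O1, C2–C5. The side chain is C1′–C9′, counted from ring C. Ring B is the 2,4-disubstituted furan and ring A is the terminal furan.

Assumption: the BOBPHOS antipode is fixed by comparing the rotation of 2 with the known (S)-aldehyde, and the descriptors of 5–7 are those of the major (5,1′-anti, Felkin) diastereomer.

## Route

Step 1
Reactants: 1 penta-1,4-diene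
Product: 2 (2S)-2-methylpent-4-enal
Conditions: Rh(acac)(CO)2 (0.4 mol %), BOBPHOS (0.5 mol %, antipode giving 2S), CO/H2 1:1 (5 bar), toluene, 15–20 °C, 3 equiv 1; excess 1 distilled off, hex-5-enal removed by chromatography
Reagents that add atoms: carbon monoxide [C-]#[O+]
Why: Rh/BOBPHOS asymmetric hydroformylation is the catalyst system that prefers the branched aldehyde from plain alkyl- and allyl-substituted 1-alkenes (branched:linear about 3–5:1, about 90 % ee), so Markovnikov Rh–H addition to one of the two equivalent vinyl groups, run cold with excess diene to hold back dialdehyde and isomerisation to penta-1,3-diene, breaks the symmetry of 1 and sets C2′ as S by catalyst control of the alkene face.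

Step 2
Reactants: 3 3-methylfuran-2(5H)-one
Product: 4 trimethyl[(3-methylfuran-2-yl)oxy]silane
Conditions: TMSOTf (1.1 equiv), Et3N (1.3 equiv), CH2Cl2, 0 °C; distilled
Reagents that add atoms: trimethylsilyl trifluoromethanesulfonate C[Si](C)(C)OS(=O)(=O)C(F)(F)F
Why: Soft enolisation and O-silylation (silyl dienol ether formation) turn the butenolide into the aromatic 2-silyloxyfuran, and no stereocentre is involved.

Step 3
Reactants: 2 (2S)-2-methylpent-4-enal; 4 trimethyl[(3-methylfuran-2-yl)oxy]silane
Product: 6 (5S)-5-[(1R,2S)-1-hydroxy-2-methylpent-4-en-1-yl]-3-methylfuran-2(5H)-one, via silyl ether 5 (not isolated)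
Conditions: Bu4N[Ph3SiF2] (10 mol %), THF, −78 °C; then 1 M HCl, THF, 0 °C
Reagents that add atoms: none
Why: In this fluoride-triggered vinylogous Mukaiyama aldol addition the furan gives up its aromaticity by attacking the aldehyde through C5, the open transition state of the fluoride variant favours the 5,1′-anti (erythro) adduct (Lewis acids give syn), Felkin–Anh control gives 1′R, and only the 5,1′ relationship matters because C5 and C1′ become sp2 in step 4.

Step 4
Reactants: 6 (5S)-5-[(1R,2S)-1-hydroxy-2-methylpent-4-en-1-yl]-3-methylfuran-2(5H)-one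
Product: 8 (5E)-3-methyl-5-[(2S)-2-methylpent-4-en-1-ylidene]furan-2(5H)-one, via alkoxyphosphonium salt 7 (not isolated)
Conditions: PPh3, DIAD (1.5 equiv each), THF, −20 °C → rt, dark; residual Z isomer removed on silica
Reagents that add atoms: none
Why: In this Mitsunobu-type dehydration (the anti-selective β-elimination known for stereodefined γ-alkylidenebutenolides) the hydrazide base takes the acidic H5 antiperiplanar to the OPPh3+ group, so the 5,1′-anti adduct can only give the alkene with C4 and C2′ cis, which is 5E, while C2′ is untouched and any syn adduct ends up as the separable Z isomer.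

Step 5
Reactants: 9 furan-3-ylmethanol
Product: 10 3-(bromomethyl)furan
Conditions: PBr3 (0.4 equiv), Et2O, 0 °C; used at once in steps 6 and 7
Reagents that add atoms: phosphorus tribromide BrP(Br)Br
Why: PBr3 bromination proceeds by SN2 displacement of the phosphite ester of a primary furylmethyl alcohol, and no stereocentre is involved.

Step 6
Reactants: 11 but-2-yne; 10 3-(bromomethyl)furan
Product: 13 3-(pent-3-yn-1-yl)furan, via but-2-yn-1-yllithium 12 (not isolated)
Conditions: 11, n-BuLi, TMEDA, THF, −78 → 0 °C; then 10, −78 °C → rt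
Reagents that add atoms: none
Why: Propargylic lithiation of the symmetric alkyne is followed by SN2 alkylation with the reactive furylmethyl bromide, which occurs at the CH2 terminus and gives the 2-alkyne with little allene.

Step 7
Reactants: 13 3-(pent-3-yn-1-yl)furan; 10 3-(bromomethyl)furan
Product: 15 2-(furan-3-ylmethyl)-4-(pent-3-yn-1-yl)furan, via furyllithium 14 (not isolated)
Conditions: 2,2,6,6-tetramethylpiperidine + n-BuLi → LiTMP (1.2 equiv), THF, −78 → 0 °C; then 10, −78 °C → rt
Reagents that add atoms: none
Why: In this sterically controlled α-lithiation/SN2 alkylation the reversible deprotonation by the hindered amide (furan α-H pKa about 36, amine about 37, propargylic H untouched) settles on the unhindered C5 as it does for 3-methylthiophene, and the minor 2,3-isomer is removed by chromatography.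

Step 8
Reactants: 15 2-(furan-3-ylmethyl)-4-(pent-3-yn-1-yl)furan
Product: 18 2-(furan-3-ylmethyl)-4-[(3E)-4-methylhexa-3,5-dien-1-yl]furan, via alkenylzirconocene chloride 16 (not isolated), via alkenylzinc chloride 17 (not isolated)
Conditions: Cp2Zr(H)Cl (1.6 equiv), THF, 40 °C; ZnCl2 (1.6 equiv); Pd(PPh3)4 (5 mol %), vinyl bromide (3 equiv), THF, rt
Reagents that add atoms: vinyl bromide C=CBr
Why: Syn hydrozirconation, equilibrated by excess Cp2Zr(H)Cl so that Zr sits next to the methyl group (about 9:1 or better), then Zr-to-Zn transmetalation and Negishi coupling with retention, fix the E-trisubstituted alkene C6′=C7′.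

Step 9
Reactants: 8 (5E)-3-methyl-5-[(2S)-2-methylpent-4-en-1-ylidene]furan-2(5H)-one; 18 2-(furan-3-ylmethyl)-4-[(3E)-4-methylhexa-3,5-dien-1-yl]furan
Product: 19 (5E)-5-[(2S,4E,6E)-9-[5-(furan-3-ylmethyl)furan-3-yl]-2,6-dimethylnona-4,6-dien-1-ylidene]-3-methylfuran-2(5H)-one
Conditions: second-generation Hoveyda–Grubbs catalyst RuCl2(SIMes)(=CH-C6H4-2-OiPr) (10 mol %), 1,4-benzoquinone (10 mol %), CH2Cl2, 40 °C, Ar sparge, 1.5 equiv 8, dark
Reagents that add atoms: none
Why: In this chemoselective diene cross-metathesis only the two monosubstituted vinyl groups react (the trisubstituted alkenes, the enol-ester alkene and the furans are inert), loss of ethene drives the reaction, the conjugated C4′=C5′ bond forms as the E alkene (typically at least 10:1), and the neutral conditions leave C2′ and the 5E alkene unchanged.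

## Compound list

1 | penta-1,4-diene | C=CCC=C | starting material
2 | (2S)-2-methylpent-4-enal | O=C[C@@H](C)CC=C | intermediate
3 | 3-methylfuran-2(5H)-one | CC1=CCOC1=O | starting material
4 | trimethyl[(3-methylfuran-2-yl)oxy]silane | Cc1ccoc1O[Si](C)(C)C | intermediate
5 | (5S)-3-methyl-5-{(1R,2S)-2-methyl-1-[(trimethylsilyl)oxy]pent-4-en-1-yl}furan-2(5H)-one | CC1=C[C@@H]([C@H](O[Si](C)(C)C)[C@@H](C)CC=C)OC1=O | intermediate
6 | (5S)-5-[(1R,2S)-1-hydroxy-2-methylpent-4-en-1-yl]-3-methylfuran-2(5H)-one | CC1=C[C@@H]([C@H](O)[C@@H](C)CC=C)OC1=O | intermediate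
7 | {(1R,2S)-2-methyl-1-[(2S)-4-methyl-5-oxo-2,5-dihydrofuran-2-yl]pent-4-en-1-yl}oxy(triphenyl)phosphonium salt of the DIAD-derived hydrazide | CC1=C[C@@H]([C@H](O[P+](c2ccccc2)(c2ccccc2)c2ccccc2)[C@@H](C)CC=C)OC1=O.CC(C)OC(=O)[N-]NC(=O)OC(C)C | intermediate
8 | (5E)-3-methyl-5-[(2S)-2-methylpent-4-en-1-ylidene]furan-2(5H)-one | CC1=C/C(=C\[C@@H](C)CC=C)OC1=O | intermediate
9 | furan-3-ylmethanol | OCc1ccoc1 | starting material
10 | 3-(bromomethyl)furan | BrCc1ccoc1 | intermediate
11 | but-2-yne | CC#CC | starting material
12 | but-2-yn-1-yllithium | [Li]CC#CC | intermediate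
13 | 3-(pent-3-yn-1-yl)furan | CC#CCCc1ccoc1 | intermediate
14 | [4-(pent-3-yn-1-yl)furan-2-yl]lithium | [Li]c1cc(CCC#CC)co1 | intermediate
15 | 2-(furan-3-ylmethyl)-4-(pent-3-yn-1-yl)furan | CC#CCCc1coc(Cc2ccoc2)c1 | intermediate
16 | chlorobis(cyclopentadienyl){(2E)-5-[5-(furan-3-ylmethyl)furan-3-yl]pent-2-en-2-yl}zirconium | Cl[Zr](C1C=CC=C1)(C1C=CC=C1)/C(C)=C/CCc1coc(Cc2ccoc2)c1 | intermediate
17 | chloro{(2E)-5-[5-(furan-3-ylmethyl)furan-3-yl]pent-2-en-2-yl}zinc | Cl[Zn]/C(C)=C/CCc1coc(Cc2ccoc2)c1 | intermediate
18 | 2-(furan-3-ylmethyl)-4-[(3E)-4-methylhexa-3,5-dien-1-yl]furan | C=C/C(C)=C/CCc1coc(Cc2ccoc2)c1 | intermediate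
19 | (5E)-5-[(2S,4E,6E)-9-[5-(furan-3-ylmethyl)furan-3-yl]-2,6-dimethylnona-4,6-dien-1-ylidene]-3-methylfuran-2(5H)-one | CC1=C/C(=C\[C@@H](C)C/C=C/C(C)=C/CCc2coc(Cc3ccoc3)c2)OC1=O | target

## Step count

Total steps: 9. Longest linear sequence: 5 (steps 5, 6, 7, 8, 9).

## Steps most likely to fail

**Step 1.** The branched:linear ratio or the ee may be too low, Rh–H may isomerise the doubly allylic diene, and double hydroformylation may compete. The fallback sets out from 1 and comes back at 2. It replaces hydroformylation with Zr-catalysed asymmetric carboalumination. Excess 1 with Me3Al and (+)-(NMI)2ZrCl2 (NMI = 1-neomenthylindenyl, 5 mol %) in CH2Cl2 gives dimethyl[(2S)-2-methylpent-4-en-1-yl]aluminium F1. O2 converts this into (2S)-2-methylpent-4-en-1-ol F2 in about 75 % ee. Amano PS lipase and vinyl acetate acetylate the S alcohol faster, giving (2S)-2-methylpent-4-en-1-yl acetate F3 in at least 97 % ee. K2CO3 in MeOH returns the alcohol, and Dess–Martin periodinane oxidises it to 2.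

**Step 4 (together with the anti:syn ratio of step 3).** The elimination may leak through the furanolate (E1cB) and drift towards the more stable Z alkene. The fallback sets out from 4 and comes back at 8, and it needs neither 2 nor any elimination.
- Dimethyldioxirane in acetone oxidises 4 to trimethylsilyl (2Z)-2-methyl-4-oxobut-2-enoate F4, which water closes to 5-hydroxy-3-methylfuran-2(5H)-one F5.
- The Ohira–Bestmann reagent with K2CO3 in MeOH acts on the ring-opened formyl carboxylate and gives (2Z)-2-methylpent-2-en-4-ynoic acid F6.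
- I2 and NaHCO3 in MeCN add O and I anti across the terminal alkyne (5-exo iodolactonisation) and give (5E)-5-(iodomethylidene)-3-methylfuran-2(5H)-one F7. The iodine sits where C2′ must end up.
- An enantioselective redox-relay Heck reaction of F7 with (E)-but-2-en-1-ol gives (3S,4E)-3-methyl-4-(4-methyl-5-oxofuran-2(5H)-ylidene)butanal F8 with retention of the alkene geometry. Conditions are Pd2(dba)3, a tert-butyl pyridine-oxazoline ligand of the antipode giving 3S, AgOTf and DMA at rt.
- Non-basic Lombardo methylenation (CH2Br2, Zn, TiCl4) then gives 8.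

**Step 9.** The diene may tie up the ruthenium carbene, conversion may be low, or E:Z erosion may occur at C4′=C5′. The fallback sets out from 8 and from 16 (generated from 15 as in step 8) and comes back at 19. It makes the C5′–C6′ single bond by Suzuki coupling instead of making the C4′=C5′ double bond between the two fragments.
- Alkene 8 and vinylboronic acid pinacol ester react with the second-generation Grubbs catalyst RuCl2(SIMes)(PCy3)(=CHPh). The product is (5E)-3-methyl-5-[(2S,4E)-2-methyl-5-(4,4,5,5-tetramethyl-1,3,2-dioxaborolan-2-yl)pent-4-en-1-ylidene]furan-2(5H)-one F9.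
- Quenching 16 with I2 gives 2-(furan-3-ylmethyl)-4-[(3E)-4-iodopent-3-en-1-yl]furan F10.
- Pd(PPh3)4 and aqueous K3PO4 in THF at rt join the two with retention at both alkenes to give 19.

## Further compounds

F1 | step 1 | dimethyl[(2S)-2-methylpent-4-en-1-yl]aluminium | C[Al](C)C[C@@H](C)CC=C
F2 | step 1 | (2S)-2-methylpent-4-en-1-ol | OC[C@@H](C)CC=C
F3 | step 1 | (2S)-2-methylpent-4-en-1-yl acetate | CC(=O)OC[C@@H](C)CC=C
F4 | step 4 | trimethylsilyl (2Z)-2-methyl-4-oxobut-2-enoate | O=C/C=C(/C)C(=O)O[Si](C)(C)C
F5 | step 4 | 5-hydroxy-3-methylfuran-2(5H)-one | CC1=CC(O)OC1=O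
F6 | step 4 | (2Z)-2-methylpent-2-en-4-ynoic acid | C#C/C=C(/C)C(O)=O
F7 | step 4 | (5E)-5-(iodomethylidene)-3-methylfuran-2(5H)-one | CC1=C/C(=C\I)OC1=O
F8 | step 4 | (3S,4E)-3-methyl-4-(4-methyl-5-oxofuran-2(5H)-ylidene)butanal | CC1=C/C(=C\[C@@H](C)CC=O)OC1=O
F9 | step 9 | (5E)-3-methyl-5-[(2S,4E)-2-methyl-5-(4,4,5,5-tetramethyl-1,3,2-dioxaborolan-2-yl)pent-4-en-1-ylidene]furan-2(5H)-one | CC1=C/C(=C\[C@@H](C)C/C=C/B2OC(C)(C)C(C)(C)O2)OC1=O
F10 | step 9 | 2-(furan-3-ylmethyl)-4-[(3E)-4-iodopent-3-en-1-yl]furan | I/C(C)=C/CCc1coc(Cc2ccoc2)c1
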